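**Strategy.** The carbocyclic ring of the chromene (C4a, C5, C6, C7, C8, C8a) carries oxygen on C5, C7 and C8a and carbon on C4a, C6 and C8, the pattern of a 2-acylcyclohexane-1,3,5-trione. It is therefore cut at C4a–C8a and C6–C7 into an aryl 1,3-diketone and a prenylmalonyl unit. In one operation the per-trimethylsilylated 1-(3-hydroxyphenyl)butane-1,3-dione, a 1,3-bis(silyloxy)diene, is acylated at its terminal and then its central carbon by prenylmalonyl dichloride; this closes the benzene ring with the benzoyl and prenyl groups already between the right oxygens. A prenal annulation at C4a and the C8a oxygen then adds the pyran ring.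

Key step: step 6

Remark: the enol ether double bond of 4, 5 and 11 is drawn Z (silyloxy cis to the chain), as expected from the chelated enol; it is erased in step 6, so its geometry does not affect the outcome. The target has no stereocentre.

Remark: the phenol of the benzoyl ring is capped as a trimethylsilyl ether together with the two enols and is freed again in the work-up of step 6, so no separate protection or deprotection step is planned.

Step 1
Reactants: 1 1-(3-hydroxyphenyl)ethanone; 2 ethyl acetate
Product: 3 1-(3-hydroxyphenyl)butane-1,3-dione
Conditions: NaH (4 equiv), 2 (5 equiv), THF, 0 °C → reflux; then 1 M HCl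
Reagents that add atoms: none
Why: Crossed Claisen condensation: excess NaH first turns the phenol into an inert phenoxide, the methyl ketone enolate is then acylated by ethyl acetate, and deprotonation of the β-diketone formed drives the equilibrium.

Step 2
Reactants: 3 1-(3-hydroxyphenyl)butane-1,3-dione
Product: 5 (1Z)-1,3-bis(trimethylsilyloxy)-1-[3-(trimethylsilyloxy)phenyl]buta-1,3-diene, via silyloxy enone 4 (not isolated)
Conditions: TMSOTf (3.3 equiv), Et3N (4.5 equiv), Et2O, 0 °C → rt; ether layer decanted from the ammonium triflate under argon, concentrated, used crude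
Reagents that add atoms: trimethylsilyl trifluoromethanesulfonate, C[Si](C)(C)OS(=O)(=O)C(F)(F)F
Why: Soft enolisation–silylation with TMSOTf and Et3N caps the phenol and the chelated enol to give 4, whose carbonyl is then activated by further TMSOTf so that the amine removes a proton from the methyl group, the established way from 1,3-diketones to 1,3-bis(silyloxy)-1,3-dienes.

Step 3
Reactants: 6 diethyl malonate; 7 prenyl bromide (1-bromo-3-methylbut-2-ene)
Product: 8 diethyl 2-(3-methylbut-2-enyl)propanedioate
Conditions: NaH (1.0 equiv), 6 (1.5 equiv), THF, 0 °C; then 7 (1.0 equiv), 0 °C → rt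
Reagents that add atoms: none
Why: Malonic ester alkylation by SN2 displacement of the primary allylic bromide, with the malonate in excess to hold back double alkylation.

Step 4
Reactants: 8 diethyl 2-(3-methylbut-2-enyl)propanedioate
Product: 9 2-(3-methylbut-2-enyl)propanedioic acid
Conditions: KOH (2.5 equiv), EtOH/H2O, rt → 50 °C; then 1 M HCl, 0 °C, extraction
Reagents that add atoms: potassium hydroxide, [K+].[OH-]
Why: Saponification of both esters, followed by cold acidification so that the malonic acid neither decarboxylates nor lactonises onto the prenyl double bond.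

Step 5
Reactants: 9 2-(3-methylbut-2-enyl)propanedioic acid
Product: 10 2-(3-methylbut-2-enyl)propanedioyl dichloride
Conditions: (COCl)2 (2.5 equiv), DMF (cat.), CH2Cl2, 0 °C → rt, argon sweep; volatiles removed, used at once
Reagents that add atoms: oxalyl chloride, O=C(Cl)C(=O)Cl
Why: Chlorination through the Vilsmeier-type chloroiminium species from oxalyl chloride and DMF runs at 0 °C and gives only gaseous by-products, so the HCl can be swept out before it adds to the trisubstituted alkene.

Step 6
Reactants: 5 (1Z)-1,3-bis(trimethylsilyloxy)-1-[3-(trimethylsilyloxy)phenyl]buta-1,3-diene; 10 2-(3-methylbut-2-enyl)propanedioyl dichloride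
Product: 13 (3-hydroxyphenyl)[2,4,6-trihydroxy-3-(3-methylbut-2-enyl)phenyl]methanone, via acyclic diketo acid chloride 11 (not isolated), via aryl silyl ether 12 (not isolated)
Conditions: 10 (1.0 equiv) added to 5 (1.1 equiv), CH2Cl2 (0.05 M), −78 °C → rt, no base; then 10% aq. citric acid, THF, rt
Reagents that add atoms: none
Why: Proposed new method: the terminal carbon of diene 5, the most nucleophilic site of a 1,3-bis(silyloxy)diene, should attack one acyl chloride of 10 with loss of Me3SiCl (C4a–C8a bond) to give 11, whose remaining aryl-conjugated silyl enol ether then adds through carbon to the second acyl chloride, or to the acylketene formed from it, with loss of a second Me3SiCl (C6–C7 bond), and the 2-aroylcyclohexane-1,3,5-trione so formed tautomerises to phloroglucinol 12. The closest known reaction types are the Effenberger annulation, in which malonyl dichloride acylates both α-carbons of a ketone enol ether to a cyclohexane-1,3,5-trione, and the [3+3] cyclisations of 1,3-bis(silyloxy)-1,3-dienes with 1,3-dielectrophiles. The one ring is closed by a 6-exo-trig attack of the enol ether carbon (enol-exo) on the acyl carbon, and no stereocentre is created. The step needs C- instead of O-acylation in this closure, because attack by the enol oxygen of the neighbouring ketone would end at a 4-hydroxy-2-pyranone; in favour of carbon are the silyl cap that stays on the inner oxygen and keeps C6 a π-nucleophile, the absence of base and free enolate, and the aromatic ring that only the carbon pathway reaches. The positions of the benzoyl and prenyl groups are fixed by the two building blocks, and the aryl silyl ether of 12 is cleaved in the citric acid work-up to give 13.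

Step 7
Reactants: 13 (3-hydroxyphenyl)[2,4,6-trihydroxy-3-(3-methylbut-2-enyl)phenyl]methanone; 14 3-methylbut-2-enal
Product: 16 [5,7-dihydroxy-2,2-dimethyl-8-(3-methylbut-2-enyl)-2H-chromen-6-yl](3-hydroxyphenyl)methanone, via ortho-quinone methide 15 (not isolated)
Conditions: 14 (2 equiv), ethylenediammonium diacetate (20 mol%), toluene, 110 °C
Reagents that add atoms: none
Why: Chromene annulation by amine-catalysed Knoevenagel-type condensation of prenal at C5 of 13, the only unsubstituted carbon of the phloroglucinol ring, gives ortho-quinone methide 15, which closes by oxa-6π electrocyclisation on the oxygen para to the ketone, expected because the two hydroxyls flanking the benzoyl group stay tied up in hydrogen bonds to the carbonyl, while the 3-hydroxyphenyl ring is too weakly activated to react.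

**Compound list**

1 | 1-(3-hydroxyphenyl)ethanone | CC(=O)c1cccc(O)c1 | starting material
2 | ethyl acetate | CCOC(C)=O | starting material
3 | 1-(3-hydroxyphenyl)butane-1,3-dione | CC(=O)CC(=O)c1cccc(O)c1 | intermediate
4 | (3Z)-4-(trimethylsilyloxy)-4-[3-(trimethylsilyloxy)phenyl]but-3-en-2-one | CC(=O)/C=C(\O[Si](C)(C)C)c1cccc(O[Si](C)(C)C)c1 | intermediate (not isolated)
5 | (1Z)-1,3-bis(trimethylsilyloxy)-1-[3-(trimethylsilyloxy)phenyl]buta-1,3-diene | C=C(O[Si](C)(C)C)/C=C(\O[Si](C)(C)C)c1cccc(O[Si](C)(C)C)c1 | intermediate
6 | diethyl malonate | CCOC(=O)CC(=O)OCC | starting material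
7 | prenyl bromide (1-bromo-3-methylbut-2-ene) | CC(C)=CCBr | starting material
8 | diethyl 2-(3-methylbut-2-enyl)propanedioate | CCOC(=O)C(CC=C(C)C)C(=O)OCC | intermediate
9 | 2-(3-methylbut-2-enyl)propanedioic acid | CC(C)=CCC(C(=O)O)C(=O)O | intermediate
10 | 2-(3-methylbut-2-enyl)propanedioyl dichloride | CC(C)=CCC(C(=O)Cl)C(=O)Cl | intermediate
11 | (6Z)-2-(3-methylbut-2-enyl)-3,5-dioxo-7-(trimethylsilyloxy)-7-[3-(trimethylsilyloxy)phenyl]hept-6-enoyl chloride, racemic at C2 | CC(C)=CCC(C(=O)Cl)C(=O)CC(=O)/C=C(\O[Si](C)(C)C)c1cccc(O[Si](C)(C)C)c1 | intermediate (not isolated)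
12 | [2,4,6-trihydroxy-3-(3-methylbut-2-enyl)phenyl][3-(trimethylsilyloxy)phenyl]methanone | CC(C)=CCc1c(O)cc(O)c(C(=O)c2cccc(O[Si](C)(C)C)c2)c1O | intermediate (not isolated)
13 | (3-hydroxyphenyl)[2,4,6-trihydroxy-3-(3-methylbut-2-enyl)phenyl]methanone | CC(C)=CCc1c(O)cc(O)c(C(=O)c2cccc(O)c2)c1O | intermediate
14 | 3-methylbut-2-enal | CC(C)=CC=O | starting material
15 | 3,5-dihydroxy-4-(3-hydroxybenzoyl)-6-[(Z)-3-methylbut-2-enylidene]-2-(3-methylbut-2-enyl)cyclohexa-2,4-dien-1-one | O=C1C(CC=C(C)C)=C(O)C(C(=O)c2cccc(O)c2)=C(O)/C1=C/C=C(C)C | intermediate (not isolated)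
16 | [5,7-dihydroxy-2,2-dimethyl-8-(3-methylbut-2-enyl)-2H-chromen-6-yl](3-hydroxyphenyl)methanone | CC(C)=CCc1c(O)c(C(=O)c2cccc(O)c2)c(O)c2c1OC(C)(C)C=C2 | target

**Totals.** Total step count: 7. Longest linear sequence: 5 steps (steps 3, 4, 5, 6, 7).

**Steps most likely to fail**

Step 6 (proposed new method). The ring closure may run through the enol oxygen instead of carbon (lactonisation to a pyranone), or the acid chloride may oligomerise through its ketene before the second acylation. The fallback uses known chemistry and builds the benzophenone on a ready-made phloroglucinol ring. It sets out from prenyl bromide 7 and comes back at 13. Houben–Hoesch reaction of commercial benzene-1,3,5-triol (Oc1cc(O)cc(O)c1) with 3-hydroxybenzonitrile (N#Cc1cccc(O)c1) under ZnCl2 and HCl gas in Et2O at 0 °C should precipitate (3-hydroxyphenyl)(2,4,6-trihydroxyphenyl)methaniminium chloride F1. Boiling water should hydrolyse it to (3-hydroxyphenyl)(2,4,6-trihydroxyphenyl)methanone F2. C-Prenylation of F2 with one equivalent of 7 in 10% aq. KOH at 0 °C, at one of its two equivalent free ring carbons, should give 13, which re-enters at step 7.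

Step 7. The pyran ring may close on the hydroxyl ortho to the ketone and give the regioisomeric chromene. The fallback fixes the ring oxygen before the ring is made, sets out from 13 and comes back at 16. With one equivalent of DBU the 4-hydroxyl, the most acidic and the only non-chelated one of the phloroglucinol ring, should be alkylated by 3-chloro-3-methylbut-1-yne (CC(C)(Cl)C#C) with CuCl2·2H2O (cat.) in MeCN at 0 °C. This gives (3-hydroxyphenyl)[2,6-dihydroxy-3-(3-methylbut-2-enyl)-4-(2-methylbut-3-yn-2-yloxy)phenyl]methanone F3. Heating F3 in xylene at 140 °C should bring about aromatic propargyl Claisen rearrangement to the only free ortho carbon, a 1,5-hydrogen shift and oxa-6π closure, giving 16.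

Step 5. HCl may add across the prenyl double bond or induce lactonisation, and the dichloride may self-condense through its ketene. The fallback avoids free HCl, sets out from 9 and comes back at 10. Silylation of 9 with hexamethyldisilazane (neat, 60 °C) should give bis(trimethylsilyl) 2-(3-methylbut-2-enyl)propanedioate F4. Oxalyl chloride with catalytic DMF in CH2Cl2 at 0 °C should then exchange silyloxy for chloride on this neutral silyl ester, liberating Me3SiCl in place of HCl and giving 10.

**Further compounds**

F1 | step 6 | (3-hydroxyphenyl)(2,4,6-trihydroxyphenyl)methaniminium chloride | [NH2+]=C(c1cccc(O)c1)c1c(O)cc(O)cc1O.[Cl-]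
F2 | step 6 | (3-hydroxyphenyl)(2,4,6-trihydroxyphenyl)methanone | O=C(c1cccc(O)c1)c1c(O)cc(O)cc1O
F3 | step 7 | (3-hydroxyphenyl)[2,6-dihydroxy-3-(3-methylbut-2-enyl)-4-(2-methylbut-3-yn-2-yloxy)phenyl]methanone | CC(C)=CCc1c(O)c(C(=O)c2cccc(O)c2)c(O)cc1OC(C)(C)C#C
F4 | step 5 | bis(trimethylsilyl) 2-(3-methylbut-2-enyl)propanedioate | CC(C)=CCC(C(=O)O[Si](C)(C)C)C(=O)O[Si](C)(C)C
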